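The numbers of this flask are those of an exercise; what happens was integrated by code.

Turn every constant of this flask into a time at the charged amounts, and add the times of one catalyst turn in series, like resistances.

substrate 0.99 M; coupling partner 1.98 M; free catalyst 0.99 mM

    catalyst intermediate B → catalyst intermediate C (k1 = 11.2 s⁻¹)
    coupling partner → decomposed reagent (k2 = 2.91 × 10⁻⁴ s⁻¹)
    catalyst intermediate C → by-product + catalyst intermediate D (k3 = 8.61 s⁻¹)
    catalyst intermediate D ⇌ free catalyst + target (K4 = 2.8 M, k4 = 14.9 s⁻¹)
    2 coupling partner → self-condensation product (k5 = 0.00484 L mol⁻¹ s⁻¹)
    coupling partner + catalyst intermediate A → catalyst intermediate B (k6 = 7.69 L mol⁻¹ s⁻¹)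
    substrate + free catalyst ⇌ catalyst intermediate A (K7 = 0.574 L mol⁻¹, k7 = 11.6 L mol⁻¹ s⁻¹)

- for a step with 2 of a species take k times the square, and two of it per event
- charge of substrate (flask): 0.99 M

- apparent order in coupling partner when 20% of the substrate are converted (percent change of the rate of making target for one percent more coupling partner charged)

| stage of the turn | time at the charge |
|---|---|
| substrate binds | 0.0871 s |
| catalyst intermediate B turns | 0.0893 s |
| catalyst intermediate C turns | 0.116 s |
| catalyst intermediate D releases target | 0.0671 s |
| coupling partner joins, with fall-back | 0.181 s |

The last row is the bare joining time 0.0657 s widened 2.76-fold, because catalyst intermediate A falls back to free catalyst faster than free catalyst binds substrate. The rows add up to a turnover time of 0.541 s, and since the last row is the one that holds [coupling partner], our first estimate of the order is its share, 0.335.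

But [coupling partner] does not stay at its charge. Self-condensation against the turnover gives 20.7: this is the waste ratio, coupling partner taken by self-condensation per coupling partner taken by the cycle. The half-life by self-condensation is 52.2 s, while reaching 20% conversion at the charged rate takes 108 s, twice as long, so the point asked lies after a real fall.

With [coupling partner] near 0.644 M at that time, the joining row grows to 0.557 s and its share to 0.608. Yet that is the order in the coupling partner present, not the charged one. By the second-order fall at a fixed time, one percent more charge gives about a third of a percent more coupling partner present, but the question fixes conversion, not time, and a larger charge shortens the joining row, so that conversion comes sooner. We cannot finish that by hand, so we commit to the middle of the two shares, 0.471.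

The forecast gives 0.35, which it places “close to the roughly one-third share of the partner-dependent term in the cycle's resistance at the initial concentration”. Ours is higher.

This flask gives 0.54, more than either estimate and less than the later share. The waste ratio, 20.7 as reckoned at the charge, stands as a reading of 0.29 at 12.0 min, so by then self-condensation takes less coupling partner than the joining step, with 2.7% of the charge left.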